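The readings stem from a simulated flask for an exercise; scatter was added.

- Early in the two runs made so far, where end groups J and D join into links X, more of the lost J has reached X in the east run (65.8% at 3.00 min) than in the more dilute north run (36.3% at 8.00 min).

| setting | north | east | midnight | autumn | noon | winter |
|---|---|---|---|---|---|---|
| J | 0.041 M | 0.17 M | 0.060 M | 0.080 M | 0.12 M | 0.20 M |
| D | 1.1 equiv | 1.1 equiv | 1.10 equiv | 1.10 equiv | 1.10 equiv | 1.10 equiv |
| remark | run made earlier | run made earlier |  |  |  |  |
| time |  |  | 1.0 h | 1.0 h | 1.0 h | 1.0 h |

| run | time / min | X / % | J / % |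
|---|---|---|---|
| north | 8.00 | 26.4 | 27.2 |
| north | 15.0 | 29.9 | 12.0 |
| north | 20.0 | 31.0 | 7.2 |
| north | 30.0 | 33.2 | 7.5 |
| north | 40.0 | 34.1 | 6.1 |
| east | 3.00 | 38.4 | 41.6 |
| east | 8.00 | 47.5 | 17.4 |
| east | 15.0 | 49.4 | 8.4 |
| east | 25.0 | 50.6 | 4.8 |
| east | 30.0 | 53.1 | 3.1 |
| east | 40.0 | 51.8 | 3.4 |

(standard deviation of a reading: 1 percentage point)

* [X] at the end for midnight, autumn, noon, winter, in this order
* the course of these numbers from the first flask to the last (rises, then falls / hardly changes / rises all the way / falls, then rises / falls all the way)

- the numbers in the tables scatter with a standard deviation of 1 percentage point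
- "hardly changes" means that all values lie within two and a half points (for a concentration: within two and a half percent of the largest)

- I compare two rates: the rate into X, which I take to grow as the square of cJ, and the rate of loss elsewhere, which I take to grow as cJ. Their ratio is then cJ/c*, where c* is a concentration I read from the runs below.
- I solve both ends and join them. Far below c*, the share of J reaching X grows in step with cJ; far above it, the share levels at a ceiling. So share = ceiling × cJ/(cJ + c*).
- The last two readings of each run give plateaus of 33.6% for north and 52.4% for east. From these I read c*, the crossover concentration, the charged cJ where the two rates are equal, as 0.0367 M, with a ceiling of 63.8%. Both are readings and carry the scatter.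
- By 40.0 min the north run holds 6.1% J, and the new flasks get 1.0 h, so I take their ends as plateaus. My row is 0.0237 M, 0.0350 M, 0.0586 M, 0.108 M, which rises all the way.
- The forecast, which sees “a lower-order side path”, gives 0.024 M, 0.035 M, 0.058 M, 0.11 M, and says rises all the way. We differ in the last digit at noon.
- The flasks give 0.0242 M, 0.0353 M, 0.0589 M, 0.108 M: rises all the way.

    J + D → X + L (k = 2.00 M⁻¹ min⁻¹)
    2 D → Q (k = 1.20 M⁻¹ min⁻¹)
    J ⇌ Z (K = 10.0, k = 0.110 min⁻¹)
    J + L → G (k = 0.0910 M⁻¹ min⁻¹)

- In midnight, J + D → X + L does half of its turnover by 2.61 min and 96% of it by 0.500 h, while D falls to 12.4% of its charge and Z comes to hold 55.0% of the J charged. Midnight is charged at cJ/c* = 1.63, where the curve gives 39.6%, and at 1.00 h the flask holds X 40.4%. Winter is charged at cJ/c* = 5.45, where the curve gives 53.9%, and at 1.00 h that flask holds X 54.2%, with D, charged at 1.10 equiv yet the limiting reagent there, down to 1.41% of its charge.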